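## Retrosynthetic overview

Ring A = cyclohexenone, ring B = tetrahydrofuran (C2–O–C9), ring C = oxepane (C3–O–C16), ring D = oxonane.

1. Ring D is closed last by ring-closing metathesis of a C4-allyl/C9-methallyl diene; the 6-OAc/7-OH pair comes from the (Z)-C6=C7 alkene by ketohydroxylation and OH-directed reduction.
2. Ring B: C2–OH closes on a C9 aldehyde (methyl acetal); C8 then enters by C-methallylation at C9, and C4–C5 by chelation-controlled allylation of a C4 aldehyde.
3. Rings A and C form together in an intramolecular Diels–Alder reaction: 2-silyloxydiene (C11–C14) plus (Z)-γ-silyloxy enoate (C1=C10), tethered through the C3–O–C16 ether. Saegusa oxidation then gives the C11–C13 enone.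
4. The tether comes from Pd-catalysed asymmetric etherification of isoprene monoxide with a γ-hydroxy enone (sets C3); C2 from asymmetric propiolate addition; C15 from (S)-β-methyl-γ-butyrolactone.
5. Ring order: A + C (one operation) → B → D.

Assumption: locants C1–C20 follow the briarellin (eunicellane) numbering of the target, and the ligand antipodes named in steps 2 and 4 are those expected to give the stated configurations (the other antipode is used if the observed sense is opposite).

## Route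

Step 1
Reactants: 1 (S)-4-methyldihydrofuran-2(3H)-one; 2 (E)-1-bromoprop-1-ene
Product: 4 (2S,5E)-1-hydroxy-2-methylhept-5-en-4-one, via (E)-prop-1-enyllithium 3 (not isolated)
Conditions: 2, t-BuLi (2 equiv), Et2O, −78 °C; then 1, THF, −78 °C; aq NH4Cl
Reagents that add atoms: none
Why: Acyl substitution of the lactone by one equivalent of the vinyllithium (the lithium lactolate survives at −78 °C and collapses only on work-up) gives the γ-hydroxy (E)-enone, Br/Li exchange retaining the E geometry and C15 coming unchanged from 1.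

Step 2
Reactants: 4 (2S,5E)-1-hydroxy-2-methylhept-5-en-4-one; 5 2-methyl-2-vinyloxirane (racemic)
Product: 6 (2S,5E)-1-{[(2R)-1-hydroxy-2-methylbut-3-en-2-yl]oxy}-2-methylhept-5-en-4-one
Conditions: Pd2(dba)3·CHCl3 (1 mol %), (S,S)-DACH-phenyl Trost ligand (3 mol %), Et3B (2 mol %), CH2Cl2, rt
Reagents that add atoms: none
Why: Trost dynamic kinetic asymmetric allylic etherification of the vinyl epoxide (boron-mediated delivery of the alcohol to the branched π-allyl terminus) forms the tertiary ether and sets C3 (R) by ligand control.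

Step 3
Reactants: 6
Product: 7 (2R)-2-methyl-2-{[(2S,5E)-2-methyl-4-oxohept-5-en-1-yl]oxy}but-3-enal
Conditions: Dess–Martin periodinane, CH2Cl2, 0 °C to rt
Reagents that add atoms: none
Why: Dess–Martin oxidation of the neopentyl primary alcohol gives a non-enolisable α-alkoxy aldehyde without touching the enone or C3.

Step 4
Reactants: 7; 8 methyl propiolate
Product: 10 methyl (4R,5R)-4-hydroxy-5-methyl-5-{[(2S,5E)-2-methyl-4-oxohept-5-en-1-yl]oxy}hept-6-en-2-ynoate, via methylzinc propiolate 9 (not isolated)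
Conditions: 8 (2.8 equiv), Me2Zn (2.9 equiv), (R,R)-ProPhenol (20 mol %), Ph3P=O (40 mol %), toluene, 4 °C; aq NH4Cl
Reagents that add atoms: none
Why: Dinuclear zinc–ProPhenol asymmetric alkynylation adds the zinc acetylide to the Re face of the aldehyde under catalyst control (the Me/vinyl pair on C3 gives no useful substrate bias), setting C2 (R); the enone ketone is inert to alkynylzinc.

Step 5
Reactants: 10
Product: 11 methyl (4R,5R)-5-methyl-5-{[(2S,3Z,5E)-2-methyl-4-(triethylsilyloxy)hepta-3,5-dien-1-yl]oxy}-4-(triethylsilyloxy)hept-6-en-2-ynoate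
Conditions: TESOTf (2.5 equiv), Et3N (4 equiv), CH2Cl2, −78 to 0 °C
Reagents that add atoms: triethylsilyl trifluoromethanesulfonate, CC[Si](CC)(CC)OS(=O)(=O)C(F)(F)F
Why: Soft enolisation–silylation protects C2–OH and converts the enone by α′-deprotonation at C14 into the cross-conjugated (Z)-2-silyloxydiene (C15 "outside"), with no stereocentre created.

Step 6
Reactants: 11
Product: 12 methyl (2Z,4R,5R)-5-methyl-5-{[(2S,3Z,5E)-2-methyl-4-(triethylsilyloxy)hepta-3,5-dien-1-yl]oxy}-4-(triethylsilyloxy)hepta-2,6-dienoate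
Conditions: H2 (1 atm), Pd/CaCO3 poisoned with Pb(OAc)2 (Lindlar catalyst), quinoline, EtOAc, 0 °C
Reagents that add atoms: none
Why: Lindlar semihydrogenation (syn H2 delivery) gives the (Z)-enoate faster than the silyloxydiene or the hindered vinyl group reacts.

Step 7
Reactants: 12
Product: 13 methyl (1R,2R,5S,5aS,8S,9S,9aR)-2-ethenyl-2,5,8-trimethyl-1,6-bis(triethylsilyloxy)-1,2,4,5,5a,8,9,9a-octahydro-3-benzoxepine-9-carboxylate (rings A and C)
Conditions: toluene (0.005 M), BHT, 135 °C, sealed tube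
Reagents that add atoms: none
Why: Thermal type 1 intramolecular Diels–Alder reaction forms rings A and C at once: the electron-rich 2-silyloxydiene adds to the (Z)-enoate with ester and tether endo, the allylic C2–H eclipsing the alkene (A(1,3) strain) and the diene arriving on the C3 face anti to the C2 silyloxy group, which sets C1, C10 and C14 (H1, H10, H14 all cis; C14 trans to C3 across the future ring B), C11 being transient.

Step 8
Reactants: 13
Product: 14 (1R,2R,5S,5aS,8S,9S,9aR)-2-ethenyl-2,5,8-trimethyl-1,6-bis(triethylsilyloxy)-1,2,4,5,5a,8,9,9a-octahydro-3-benzoxepine-9-carbaldehyde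
Conditions: i-Bu2AlH (1.15 equiv), CH2Cl2, −78 °C; Rochelle salt
Reagents that add atoms: none
Why: Low-temperature i-Bu2AlH partial reduction stops at the aluminium hemiacetal and releases the C9 aldehyde on work-up, the silyl ether and silyl enol ether being inert.

Step 9
Reactants: 14
Product: 16 tricyclic methyl acetal (rings A, B, C; 9-OMe anti to ring A, C3 bearing CH3 and vinyl), via enone aldehyde 15 (not isolated)
Conditions: Pd(OAc)2 (1.1 equiv), MeCN, rt; then MeOH, PPTS (0.3 equiv), rt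
Reagents that add atoms: methanol, CO
Why: Saegusa–Ito oxidation (Pd enolate at C12, β-hydride loss from C11) gives the C11=C12–C13=O enone regiospecifically, and acidic methanolysis of the C2 silyl ether lets C2–OH close on the cis C9 aldehyde as the methyl acetal (ring B), C9 being an inconsequential anomeric centre.

Step 10
Reactants: 16
Product: 18 tricyclic C4 aldehyde (C3 bearing CH3 and CHO), via vicinal diol 17 (not isolated)
Conditions: OsO4 (2 mol %), NaIO4 (4 equiv), 2,6-lutidine, dioxane/H2O 3:1, rt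
Reagents that add atoms: osmium tetroxide, O=[Os](=O)(=O)=O (catalytic oxygen carrier); sodium periodate, [Na+].[O-]I(=O)(=O)=O (re-oxidant supplying that oxygen)
Why: Lemieux–Johnson oxidation (dihydroxylation then glycol cleavage) removes the terminal carbon of the monosubstituted vinyl group in preference to the electron-poor trisubstituted enone alkene.

Step 11
Reactants: 18; 19 allyltributylstannane
Product: 20 (4S)-homoallylic alcohol (C4–OH, C5H2–C6H=CH2 on C3; tricycle unchanged)
Conditions: 19 (2 equiv), MgBr2·OEt2 (3 equiv), CH2Cl2, −78 to −20 °C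
Reagents that add atoms: none
Why: Chelation-controlled (Cram-chelate) allylation: MgBr2 bridges the aldehyde and the ring C ether oxygen, and the allylstannane attacks from the C18 methyl side and not the C2 ring side, setting C4 (S).

Step 12
Reactants: 20
Product: 21 C4 tert-butyldimethylsilyl ether of 20
Conditions: TBSOTf (1.5 equiv), 2,6-lutidine, CH2Cl2, −78 °C
Reagents that add atoms: tert-butyldimethylsilyl trifluoromethanesulfonate, CC(C)(C)[Si](C)(C)OS(=O)(=O)C(F)(F)F
Why: Silyl ether formation masks C4–OH, which would otherwise trap the C9 oxocarbenium ion and be oxidised or acetylated later.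

Step 13
Reactants: 21; 22 trimethyl(2-methylallyl)silane
Product: 23 C9 methallyl tricycle (C8H2–C7(CH3)=CH2 on C9, cis to C3 across ring B)
Conditions: 22 (4 equiv), TMSOTf (0.3 equiv), CH2Cl2, −78 to −40 °C
Reagents that add atoms: none
Why: Hosomi–Sakurai C-glycosylation: the C9 oxocarbenium ion, held in the C1-down envelope by the trans-fused oxepane and cis-fused ring A, is attacked inside the envelope on the face anti to pseudoaxial C11, giving the 2,9-cis tetrahydrofuran (C9 R).

Step 14
Reactants: 23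
Product: 24 tetracyclic (Z)-C6=C7 oxonene (rings A–D, C4–OTBS)
Conditions: RuCl2(=CHPh)(SIMes)(PCy3) (second-generation Grubbs catalyst, 10 mol %), CH2Cl2 (0.002 M), 40 °C
Reagents that add atoms: none
Why: Ring-closing metathesis of the monosubstituted and 1,1-disubstituted alkenes closes the nine-membered ring D, the cis C2/C9 arms pre-organising the diene and the ring size enforcing the (Z)-trisubstituted alkene.

Step 15
Reactants: 24
Product: 25 (7S)-7-hydroxy-6-ketone (α-ketol; C4–OTBS)
Conditions: RuCl3 (1 mol %), KHSO5 (as 2KHSO5·KHSO4·K2SO4, 5 equiv), NaHCO3, EtOAc/MeCN/H2O 6:6:1, rt, 10 min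
Reagents that add atoms: potassium peroxymonosulfate, [K+].[O-]S(=O)(=O)OO (both new oxygen atoms, relayed through RuO4)
Why: RuO4-catalysed ketohydroxylation: syn addition to the peripheral face of the electron-rich ring alkene (the face opposite the C1/C10 bridge) and in situ oxidation at the secondary carbon give the C6 ketone and set the C7 tertiary alcohol (S), the enone alkene reacting far more slowly.

Step 16
Reactants: 25
Product: 26 (6S,7S)-6,7-diol (C4–OTBS)
Conditions: Me4NBH(OAc)3 (5 equiv), MeCN/AcOH 1:1, −30 °C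
Reagents that add atoms: none
Why: Hydroxy-directed (Evans–Saksena type) reduction: the acetoxyborohydride bound to C7–OH delivers hydride to the same face of the C6 ketone, giving the trans 6S,7S diol, while the undirected enone carbonyl is not reduced.

Step 17
Reactants: 26
Product: 27 C6 acetate (C4–OTBS, C7–OH free)
Conditions: Ac2O (3 equiv), DMAP (cat.), pyridine, CH2Cl2, 0 °C to rt
Reagents that add atoms: acetic anhydride, CC(=O)OC(C)=O
Why: DMAP-catalysed acylation takes only the secondary C6–OH, C7–OH being tertiary and C4–OH silylated.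

Step 18
Reactants: 27
Product: 28 CNP0336530.3 (target)
Conditions: HF·pyridine, THF/pyridine, 0 °C to rt
Reagents that add atoms: none
Why: Fluoride-mediated silyl ether cleavage under buffered acidic conditions frees C4–OH without acetate migration or damage to the enone and tertiary alcohol.

## Compound list

1 | (S)-4-methyldihydrofuran-2(3H)-one | C[C@@H]1COC(=O)C1 | starting material
2 | (E)-1-bromoprop-1-ene | C/C=C/Br | starting material
3 | (E)-prop-1-en-1-yllithium | C/C=C/[Li] | intermediate (not isolated)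
4 | (2S,5E)-1-hydroxy-2-methylhept-5-en-4-one | C/C=C/C(=O)C[C@H](C)CO | intermediate
5 | 2-methyl-2-vinyloxirane (isoprene monoxide, racemic) | CC1(C=C)CO1 | starting material
6 | (2S,5E)-1-{[(2R)-1-hydroxy-2-methylbut-3-en-2-yl]oxy}-2-methylhept-5-en-4-one | C/C=C/C(=O)C[C@H](C)CO[C@](C)(C=C)CO | intermediate
7 | (2R)-2-methyl-2-{[(2S,5E)-2-methyl-4-oxohept-5-en-1-yl]oxy}but-3-enal | C/C=C/C(=O)C[C@H](C)CO[C@](C)(C=C)C=O | intermediate
8 | methyl propiolate | C#CC(=O)OC | starting material
9 | methyl 3-(methylzincio)prop-2-ynoate | C[Zn]C#CC(=O)OC | intermediate (not isolated)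
10 | methyl (4R,5R)-4-hydroxy-5-methyl-5-{[(2S,5E)-2-methyl-4-oxohept-5-en-1-yl]oxy}hept-6-en-2-ynoate | C/C=C/C(=O)C[C@H](C)CO[C@](C)(C=C)[C@H](O)C#CC(=O)OC | intermediate
11 | methyl (4R,5R)-5-methyl-5-{[(2S,3Z,5E)-2-methyl-4-(triethylsilyloxy)hepta-3,5-dien-1-yl]oxy}-4-(triethylsilyloxy)hept-6-en-2-ynoate | C/C=C/C(O[Si](CC)(CC)CC)=C/[C@H](C)CO[C@](C)(C=C)[C@H](O[Si](CC)(CC)CC)C#CC(=O)OC | intermediate
12 | methyl (2Z,4R,5R)-5-methyl-5-{[(2S,3Z,5E)-2-methyl-4-(triethylsilyloxy)hepta-3,5-dien-1-yl]oxy}-4-(triethylsilyloxy)hepta-2,6-dienoate | C/C=C/C(O[Si](CC)(CC)CC)=C/[C@H](C)CO[C@](C)(C=C)[C@H](O[Si](CC)(CC)CC)/C=C\C(=O)OC | intermediate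
13 | methyl (1R,2R,5S,5aS,8S,9S,9aR)-2-ethenyl-2,5,8-trimethyl-1,6-bis(triethylsilyloxy)-1,2,4,5,5a,8,9,9a-octahydro-3-benzoxepine-9-carboxylate | C=C[C@@]2(C)OC[C@@H](C)[C@@H]3C(O[Si](CC)(CC)CC)=C[C@H](C)[C@H](C(=O)OC)[C@@H]3[C@H]2O[Si](CC)(CC)CC | intermediate
14 | (1R,2R,5S,5aS,8S,9S,9aR)-2-ethenyl-2,5,8-trimethyl-1,6-bis(triethylsilyloxy)-1,2,4,5,5a,8,9,9a-octahydro-3-benzoxepine-9-carbaldehyde | C=C[C@@]2(C)OC[C@@H](C)[C@@H]3C(O[Si](CC)(CC)CC)=C[C@H](C)[C@H](C=O)[C@@H]3[C@H]2O[Si](CC)(CC)CC | intermediate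
15 | (1R,2R,5S,5aS,9R,9aS)-2-ethenyl-2,5,8-trimethyl-6-oxo-1-(triethylsilyloxy)-1,2,4,5,5a,6,9,9a-octahydro-3-benzoxepine-9-carbaldehyde | C=C[C@@]2(C)OC[C@@H](C)[C@@H]3C(=O)C=C(C)[C@H](C=O)[C@@H]3[C@H]2O[Si](CC)(CC)CC | intermediate (not isolated)
16 | tricyclic methyl acetal, rings A/B/C: 2,9-epoxy-9-methoxy and 3,16-epoxy, C11=C12–C13=O enone, C3 with CH3 and vinyl; (1S,2R,3R,9S,10R,14S,15S), major anomer drawn | C=C[C@@]2(C)OC[C@@H](C)[C@@H]3C(=O)C=C(C)[C@H]4[C@@H]3[C@H]2O[C@@H]4OC | intermediate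
17 | diol from 16: C3 bears CH(OH)CH2OH (C4 epimers, centre undefined); other centres as in 16 | OCC(O)[C@@]2(C)OC[C@@H](C)[C@@H]3C(=O)C=C(C)[C@H]4[C@@H]3[C@H]2O[C@@H]4OC | intermediate (not isolated)
18 | tricyclic C4 aldehyde: C3 bears CH3 and CHO; other centres as in 16 | O=C[C@@]2(C)OC[C@@H](C)[C@@H]3C(=O)C=C(C)[C@H]4[C@@H]3[C@H]2O[C@@H]4OC | intermediate
19 | allyltributylstannane | C=CC[Sn](CCCC)(CCCC)CCCC | starting material
20 | (4S)-homoallylic alcohol: C3 bears CH3 and (S)-CH(OH)CH2CH=CH2; other centres as in 16 | C=CC[C@H](O)[C@@]2(C)OC[C@@H](C)[C@@H]3C(=O)C=C(C)[C@H]4[C@@H]3[C@H]2O[C@@H]4OC | intermediate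
21 | C4 tert-butyldimethylsilyl ether of 20 | C=CC[C@H](O[Si](C)(C)C(C)(C)C)[C@@]2(C)OC[C@@H](C)[C@@H]3C(=O)C=C(C)[C@H]4[C@@H]3[C@H]2O[C@@H]4OC | intermediate
22 | trimethyl(2-methylallyl)silane | CC(=C)C[Si](C)(C)C | starting material
23 | C9 methallyl tricycle (9R; C8 cis to C3 on ring B; C4–OTBS, C4 allyl) | C=CC[C@H](O[Si](C)(C)C(C)(C)C)[C@@]2(C)OC[C@@H](C)[C@@H]3C(=O)C=C(C)[C@H]4[C@@H]3[C@H]2O[C@@H]4CC(C)=C | intermediate
24 | tetracyclic (6Z)-oxonene: rings A–D, C6=C7(CH3), C4–OTBS; ring centres as in 28 | C1/C(C)=C\C[C@H](O[Si](C)(C)C(C)(C)C)[C@@]2(C)OC[C@@H](C)[C@@H]3C(=O)C=C(C)[C@H]4[C@@H]3[C@H]2O[C@@H]41 | intermediate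
25 | (7S)-7-hydroxy-6-oxo tetracycle (C4–OTBS) | O=C1C[C@H](O[Si](C)(C)C(C)(C)C)[C@@]2(C)OC[C@@H](C)[C@@H]3C(=O)C=C(C)[C@H]4[C@@H]3[C@H]2O[C@@H]4C[C@]1(C)O | intermediate
26 | (6S,7S)-6,7-dihydroxy tetracycle (C4–OTBS) | O[C@H]1C[C@H](O[Si](C)(C)C(C)(C)C)[C@@]2(C)OC[C@@H](C)[C@@H]3C(=O)C=C(C)[C@H]4[C@@H]3[C@H]2O[C@@H]4C[C@]1(C)O | intermediate
27 | (6S,7S)-6-acetoxy-7-hydroxy tetracycle (C4–OTBS) | CC(=O)O[C@H]1C[C@H](O[Si](C)(C)C(C)(C)C)[C@@]2(C)OC[C@@H](C)[C@@H]3C(=O)C=C(C)[C@H]4[C@@H]3[C@H]2O[C@@H]4C[C@]1(C)O | intermediate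
28 | CNP0336530.3, (1S,2R,3R,4S,6S,7S,9R,10R,14S,15S) | CC(=O)O[C@H]1C[C@H](O)[C@@]2(C)OC[C@@H](C)[C@@H]3C(=O)C=C(C)[C@H]4[C@@H]3[C@H]2O[C@@H]4C[C@]1(C)O | target

## Step count and risks

Total: 18 steps. Longest linear sequence: 18 steps, from lactone 1; all other inputs are commercial.

**Step 7 (intramolecular Diels–Alder).** The tether closes a seven-membered ring, the (Z)-enoate is only a moderate dienophile, and an exo mode or addition to the C3 vinyl group could compete. An exo (C14-epimeric) adduct could be equilibrated later, because C14 is α to the C13 ketone. Fallback, an anionic ring construction in place of the thermal cycloaddition: starting from 10, TESCl/imidazole gives methyl (4R,5R)-5-methyl-5-{[(2S,5E)-2-methyl-4-oxohept-5-en-1-yl]oxy}-4-(triethylsilyloxy)hept-6-en-2-ynoate F1. Lindlar reduction gives the corresponding (2Z)-enoate with the ketone left free, F2. LDA (THF, −78 to −20 °C) forms the kinetic cross-conjugated lithium dienolate at C14. This adds to C1 through a lithium-chelated Michael transition state, and the resulting ester enolate (C10) closes onto the enone at C11 (double Michael ring closure). Quenching the C12=C13 enolate with TESCl returns to 13; the C11 configuration is irrelevant because it is removed in step 9.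

**Step 14 (ring-closing metathesis).** This forms a trisubstituted alkene in a nine-membered ring on a rigid tricycle. Fallback, ring D closed at C6–C7 by a Nozaki–Hiyama–Kishi reaction: starting from 21, (2-bromoallyl)trimethylsilane/TMSOTf gives the C9 2-bromoallyl tricycle F3. OsO4/NaIO4 cleaves the C4 allyl group to the C6 aldehyde F4. CrCl2/NiCl2 (cat.) in DMSO at high dilution closes the ring to the (6S)-allylic alcohol with an exocyclic C7 methylene, F5. Ac2O/DMAP gives the C6 acetate F6. Mukaiyama hydration (Co(acac)2, PhSiH3, O2) of the 1,1-disubstituted alkene installs the C7 tertiary alcohol from the peripheral face and returns to 27.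

**Step 15 (ketohydroxylation).** The face of attack on the medium-ring alkene is inferred, not demonstrated, and RuO4 could over-oxidise. If the C7 alcohol of 25 proves epimeric (oxidant attack on the C1/C10-side face), that preference is used for anti-dioxygenation instead: starting from 24, dimethyldioxirane gives the (6S,7R)-6,7-epoxide F7, in which C6–O already has the target configuration. Sc(OTf)3-catalysed hydrolysis opens it at tertiary C7 with inversion and returns directly to 26.

Further compounds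
F1 | step 7 | methyl (4R,5R)-5-methyl-5-{[(2S,5E)-2-methyl-4-oxohept-5-en-1-yl]oxy}-4-(triethylsilyloxy)hept-6-en-2-ynoate | C/C=C/C(=O)C[C@H](C)CO[C@](C)(C=C)[C@H](O[Si](CC)(CC)CC)C#CC(=O)OC
F2 | step 7 | methyl (2Z,4R,5R)-5-methyl-5-{[(2S,5E)-2-methyl-4-oxohept-5-en-1-yl]oxy}-4-(triethylsilyloxy)hepta-2,6-dienoate | C/C=C/C(=O)C[C@H](C)CO[C@](C)(C=C)[C@H](O[Si](CC)(CC)CC)/C=C\C(=O)OC
F3 | step 14 | C9 2-bromoallyl tricycle (C4–OTBS, C4 allyl; centres as in 23) | C=CC[C@H](O[Si](C)(C)C(C)(C)C)[C@@]2(C)OC[C@@H](C)[C@@H]3C(=O)C=C(C)[C@H]4[C@@H]3[C@H]2O[C@@H]4CC(Br)=C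
F4 | step 14 | C6 aldehyde of F3 (C5H2–CHO on C4) | O=CC[C@H](O[Si](C)(C)C(C)(C)C)[C@@]2(C)OC[C@@H](C)[C@@H]3C(=O)C=C(C)[C@H]4[C@@H]3[C@H]2O[C@@H]4CC(Br)=C
F5 | step 14 | (6S)-6-hydroxy-7-methylidene tetracycle (C4–OTBS) | O[C@H]1C[C@H](O[Si](C)(C)C(C)(C)C)[C@@]2(C)OC[C@@H](C)[C@@H]3C(=O)C=C(C)[C@H]4[C@@H]3[C@H]2O[C@@H]4CC1=C
F6 | step 14 | (6S)-6-acetoxy-7-methylidene tetracycle (C4–OTBS) | CC(=O)O[C@H]1C[C@H](O[Si](C)(C)C(C)(C)C)[C@@]2(C)OC[C@@H](C)[C@@H]3C(=O)C=C(C)[C@H]4[C@@H]3[C@H]2O[C@@H]4CC1=C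
F7 | step 15 | (6S,7R)-6,7-epoxide of 24 (oxygen on the C1/C10-side face) | C[C@]12O[C@H]1C[C@H](O[Si](C)(C)C(C)(C)C)[C@@]3(C)OC[C@@H](C)[C@@H]4C(=O)C=C(C)[C@H]5[C@@H]4[C@H]3O[C@@H]5C2
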